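**Assumption:** the target, 4-[(2,4-dimethoxy-6-pentylbenzoyl)oxy]-2-methoxy-6-propylbenzoic acid, has no stereocentre, so no stereocontrol is needed. LDA is used as the commercial solution.

## Retrosynthetic overview

1. The free acid comes from its methyl ester by SN2 cleavage of the O–CH3 bond, which leaves the depside ester untouched.
2. Key disconnection: the depside aryl C–O bond, made by joining the carboxylate oxygen of 2,4-dimethoxy-6-pentylbenzoic acid to C4–H of methyl 2-methoxy-6-propylbenzoate (one-pot C–H borylation, then copper acyloxylation).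
3. Each half comes from a commercial ortho-toluic acid derivative by benzylic (lateral) alkylation: n-butyl iodide for the pentyl arm, ethyl iodide for the propyl arm.
4. No ring is formed; both benzene rings are bought intact.

## Route

Step 1
Reactants: 1 2,4-dimethoxy-6-methylbenzoic acid
Product: 3 2,4-dimethoxy-6-pentylbenzoic acid, via dilithio dianion 2 (not isolated)
Conditions: LDA (2.3 equiv), THF, −78 → 0 °C; n-BuI (1.3 equiv), −78 °C → rt; 1 M HCl work-up
Reagents that add atoms: 1-iodobutane, CCCCI
Why: Lateral lithiation of an ortho-toluic acid (carboxylate/benzylic dianion) followed by SN2 alkylation; LDA gives the thermodynamic benzylic anion, not ring lithiation, and the lithium carboxylate is inert to the base and to the iodide.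

Step 2
Reactants: 4 methyl 2-methoxy-6-methylbenzoate
Product: 6 methyl 2-methoxy-6-propylbenzoate, via benzylic lithium species 5 (not isolated)
Conditions: LDA (1.1 equiv), THF, −78 °C, 30 min; EtI (1.5 equiv), DMPU (2 equiv), −78 → −40 °C; aq. NH4Cl
Reagents that add atoms: iodoethane, CCI
Why: Lateral lithiation/alkylation of an ortho-toluate ester; the di-ortho-substituted ester is too hindered for fast self-condensation at −78 °C and the conjugated benzylic anion is alkylated cleanly by the primary iodide.

Step 3
Reactants: 6 methyl 2-methoxy-6-propylbenzoate; 7 bis(pinacolato)diboron; 3 2,4-dimethoxy-6-pentylbenzoic acid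
Product: 9 methyl 4-[(2,4-dimethoxy-6-pentylbenzoyl)oxy]-2-methoxy-6-propylbenzoate, via aryl pinacol boronate 8 (not isolated)
Conditions: (a) 6 (1.5 equiv), 7 (1.5 equiv), [Ir(cod)OMe]2 (1.5 mol%), dtbpy (3 mol%), THF, 80 °C (sealed), then evaporate volatiles; (b) 3 (1.0 equiv, limiting), Cu(OTf)2 (30 mol%), 2,6-lutidine (1.5 equiv), 4 Å MS, EtOAc, O2 (1 atm), 50 °C
Reagents that add atoms: none
Why: Proposed new method: a telescoped, sterically controlled arene C–H acyloxylation in which Ir(III)-trisboryl C–H borylation selects C4–H of 6 (the only ring C–H without an ortho substituent), and the crude ArBpin then transmetalates to the copper(II) carboxylate of 3 through a Cu–O–B bridge, is oxidised to aryl–Cu(III)–carboxylate and forms the aryl C–O bond by reductive elimination, with O2 returning Cu(I) to Cu(II); because the acyl carbon of 3 never becomes tetrahedral, its di-ortho substitution, which cripples ordinary acyl-transfer esterification, does not matter, and triflate/lutidine supply no competing O-nucleophile; the closest known reaction types are one-pot Ir C–H borylation/Cu C–heteroatom coupling and Chan–Lam O-arylation of simple carboxylic acids with arylboronic acids, neither shown for a crude ArBpin with a di-ortho-substituted electron-rich benzoic acid.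

Step 4
Reactants: 9 methyl 4-[(2,4-dimethoxy-6-pentylbenzoyl)oxy]-2-methoxy-6-propylbenzoate
Product: 10 4-[(2,4-dimethoxy-6-pentylbenzoyl)oxy]-2-methoxy-6-propylbenzoic acid
Conditions: anhydrous LiI (6 equiv), EtOAc, reflux, N2, dark; 1 M HCl work-up
Reagents that add atoms: none
Why: Nucleophilic (SN2) dealkylation of a methyl ester by iodide at the O–CH3 carbon, which is insensitive to the hindrance at the acyl carbon; the aryl ester has no sp3 O–C bond to attack and is shielded at its di-ortho-substituted carbonyl, and the aryl methyl ethers (phenoxide leaving groups) are far slower than the carboxylate leaving group.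

## Compound list

1 | 2,4-dimethoxy-6-methylbenzoic acid | Cc1cc(OC)cc(OC)c1C(=O)O | starting material
2 | dilithio dianion of 1 (lithium 2-(lithiomethyl)-4,6-dimethoxybenzoate, not isolated) | [Li+].[Li+].[CH2-]c1cc(OC)cc(OC)c1C(=O)[O-] | intermediate
3 | 2,4-dimethoxy-6-pentylbenzoic acid | CCCCCc1cc(OC)cc(OC)c1C(=O)O | intermediate
4 | methyl 2-methoxy-6-methylbenzoate | Cc1cccc(OC)c1C(=O)OC | starting material
5 | methyl 2-(lithiomethyl)-6-methoxybenzoate (not isolated) | [Li+].[CH2-]c1cccc(OC)c1C(=O)OC | intermediate
6 | methyl 2-methoxy-6-propylbenzoate | CCCc1cccc(OC)c1C(=O)OC | intermediate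
7 | bis(pinacolato)diboron | CC1(C)OB(OC1(C)C)B1OC(C)(C)C(C)(C)O1 | starting material
8 | methyl 2-methoxy-6-propyl-4-(4,4,5,5-tetramethyl-1,3,2-dioxaborolan-2-yl)benzoate (not isolated) | CCCc1cc(B2OC(C)(C)C(C)(C)O2)cc(OC)c1C(=O)OC | intermediate
9 | methyl 4-[(2,4-dimethoxy-6-pentylbenzoyl)oxy]-2-methoxy-6-propylbenzoate | CCCCCc1cc(OC)cc(OC)c1C(=O)Oc1cc(CCC)c(C(=O)OC)c(OC)c1 | intermediate
10 | 4-[(2,4-dimethoxy-6-pentylbenzoyl)oxy]-2-methoxy-6-propylbenzoic acid | CCCCCc1cc(OC)cc(OC)c1C(=O)Oc1cc(CCC)c(C(=O)O)c(OC)c1 | target

## Step count and risks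

Total step count: 4. Longest linear sequence: 3 steps (4 → 6 → 9 → 10, or 1 → 3 → 9 → 10).

**Step 3 (proposed new step).** The main risks are slow boron-to-copper transfer from the pinacol ester, phenol formation from adventitious water, and protodeboronation. The fallback uses known chemistry and sets out from 6 (with 7). Compound 6 is borylated exactly as in stage (a) to boronate 8, which is oxidised in the same pot with aqueous Oxone in acetone to methyl 4-hydroxy-2-methoxy-6-propylbenzoate F1. Phenol F1 is then esterified with acid 3 by the classical trifluoroacetic anhydride method for hindered depsides (TFAA, toluene, rt), which activates 3 as its mixed anhydride/acylium ion. This comes back to the route at 9.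

**Step 4.** The risks are a slow reaction in EtOAc and competing loss of the methyl ether ortho to a carbonyl on prolonged heating. The fallback changes the ester to one removed by acid and sets out from 6. Compound 6 is saponified under forcing conditions (KOH, DMSO/H2O, 100 °C) to 2-methoxy-6-propylbenzoic acid F2. Acid F2 is converted with isobutene and catalytic H2SO4 in CH2Cl2 into tert-butyl 2-methoxy-6-propylbenzoate F3. Ester F3 is taken through the step 3 protocol with 7 and 3, via tert-butyl 2-methoxy-6-propyl-4-(4,4,5,5-tetramethyl-1,3,2-dioxaborolan-2-yl)benzoate F4 (not isolated), to tert-butyl 4-[(2,4-dimethoxy-6-pentylbenzoyl)oxy]-2-methoxy-6-propylbenzoate F5. Treatment of F5 with TFA in CH2Cl2 at rt removes the tert-butyl group without touching the depside and comes back to the route at 10.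

**Step 2.** The risks are Claisen-type self-condensation of the lithiated toluate and some dialkylation. The fallback reverses the polarity of the benzylic carbon and sets out from 4. Wohl–Ziegler bromination of 4 (NBS, AIBN, PhCF3, 80 °C) gives methyl 2-(bromomethyl)-6-methoxybenzoate F6. Copper-catalysed coupling of F6 with ethylmagnesium bromide (Li2CuCl4 3 mol%, THF, −78 → −30 °C) comes back to the route at 6.

## Further compounds

F1 | step 3 | methyl 4-hydroxy-2-methoxy-6-propylbenzoate | CCCc1cc(O)cc(OC)c1C(=O)OC
F2 | step 4 | 2-methoxy-6-propylbenzoic acid | CCCc1cccc(OC)c1C(=O)O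
F3 | step 4 | tert-butyl 2-methoxy-6-propylbenzoate | CCCc1cccc(OC)c1C(=O)OC(C)(C)C
F4 | step 4 | tert-butyl 2-methoxy-6-propyl-4-(4,4,5,5-tetramethyl-1,3,2-dioxaborolan-2-yl)benzoate | CCCc1cc(B2OC(C)(C)C(C)(C)O2)cc(OC)c1C(=O)OC(C)(C)C
F5 | step 4 | tert-butyl 4-[(2,4-dimethoxy-6-pentylbenzoyl)oxy]-2-methoxy-6-propylbenzoate | CCCCCc1cc(OC)cc(OC)c1C(=O)Oc1cc(CCC)c(C(=O)OC(C)(C)C)c(OC)c1
F6 | step 2 | methyl 2-(bromomethyl)-6-methoxybenzoate | COC(=O)c1c(CBr)cccc1OC
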